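The numbers in the tables were computed with constants of no real substance; noise was put on by code.

The unit I counted in was not the molar but the natural logarithm of partner charged over partner left, which I call L. For a reaction pseudo-first-order in partner, the slope of L, in units per minute, is the rate divided by [partner].

| flask | starting material | partner | free catalyst | time |
|---|---|---|---|---|
| summer | 1.00 M | 1.10 M | 0.00200 M |  |
| winter | 0.400 M | 0.500 M | 0.00200 M |  |
| dawn | 1.00 M | 1.70 M | 0.00200 M |  |
| dusk | 3.00 M | 1.10 M | 0.00200 M |  |
| noon | 1.00 M | 0.360 M | 0.00600 M | 11 min |

| run | time / min | [target] / M |
|---|---|---|
| summer run | 0.63 | 0.060 |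
| summer run | 1.9 | 0.189 |
| summer run | 3.6 | 0.268 |
| summer run | 5.7 | 0.337 |
| summer run | 8.2 | 0.392 |
| summer run | 11 | 0.440 |
| winter run | 0.63 | 0.009 |
| winter run | 1.9 | 0.051 |
| winter run | 3.6 | 0.084 |
| winter run | 5.7 | 0.128 |
| winter run | 8.2 | 0.136 |
| winter run | 11 | 0.171 |
| dawn run | 0.63 | 0.096 |
| dawn run | 1.9 | 0.268 |
| dawn run | 3.6 | 0.416 |
| dawn run | 5.7 | 0.506 |
| dawn run | 8.2 | 0.565 |
| dawn run | 11 | 0.634 |
| dusk run | 0.63 | 0.100 |
| dusk run | 1.9 | 0.268 |
| dusk run | 3.6 | 0.382 |
| dusk run | 5.7 | 0.506 |
| dusk run | 8.2 | 0.613 |
| dusk run | 11 | 0.689 |

(readings scatter by 0.008 M)

* apparent order in [partner] of the starting rate, round the charge of the summer run (the rate where two percent of its starting material have turned into target)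
* apparent order in [starting material] of the starting rate, round the charge of the summer run (the rate where two percent of its starting material have turned into target) (one fixed amount of target, the same in the runs compared)
* target in the noon run at 11 min, as a share of the starting material charged

- Overall: starting material + partner -> target, with free catalyst as catalyst.
- Constant volume, constant temperature.
- What is held in complexes is read along with the free species.
- An order is taken over about fifteen percent of the charge, up and down.

In the summer run L rose at 0.0992 min⁻¹ over the first 1.9 min, bent at a knee between 1.9 min and 3.6 min, and ran at 0.0251 min⁻¹ over the last stretch, slower than at the start, reaching 0.511 at 11 min. I read this curve as a level approached plus a slow ramp. I supposed that the ramp grows with starting material, at b per molar per minute, and that the level belongs to the catalyst, equal at equal catalyst charge and equal time.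

The dusk run, with the same partner and catalyst charge as summer, reached a higher L of 0.984. I took mean starting material as the charge less 0.5 of the final target, so 0.780 M in summer and 2.66 M in dusk, and the gap gave b = 0.0230 L mol⁻¹ min⁻¹.

Subtracting the ramp from summer left 0.314. This is the catalyst allowance, the part of L that a charge of 0.00200 M free catalyst earns by 11 min. The same subtraction gave 0.294 in dawn and 0.339 in winter, though target at that time ranged from 0.171 M to 0.634 M, so I treated the allowance as a matter of the clock.

In the noon run partner, the limiting reagent, is charged at less than the starting material, and the free catalyst is 3.00 times that of summer. Assuming first order in catalyst and a mean starting material of 0.820 M, I reckoned L = 1.15 at 11 min, which gives 24.6% of the starting material as target.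

The forecast, which stood above my noon figure, gave orders of 0.95 in partner and 0.45 in starting material and 31% for noon, saying “this looks like product inhibition rather than catalyst death by time”. The flask gave 1.1, 0.26 and 24.9%.

    free catalyst + starting material ⇌ catalyst-substrate complex, settled at all times (19.60 L mol⁻¹)
    catalyst-substrate complex + partner → target + free catalyst (47.28 L mol⁻¹ min⁻¹)
    catalyst-substrate complex → spent catalyst + starting material (0.2760 min⁻¹)
    starting material + partner → target (0.02352 L mol⁻¹ min⁻¹)

The noon run stands as low as it does because catalyst-substrate complex goes over to spent catalyst: without that loss it gives 34.4% rather than 24.9%. The noon result means L = 1.18, and in my reckoning for the noon run the scaled allowance of 0.942 is larger than the ramp of 0.207. In the winter run, target reaching 0.200 M means L = 0.511. Supposing that the allowance earns little after 11 min, I took off 0.314 and left 0.197 for the ramp, which at a mean starting material of 0.300 M in the winter run reckons to 28.6 min, and the winter flask took 29.6 min.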